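**Retrosynthetic overview**
1. The C9 tiglate, the C3 senecioate and the C7 isopropenyl group are added last, to the bare trans-decalone 11 (enolate hydroxylation/acylation, acylation, Pd enolate alkenylation).
2. 11 comes from the cis-4,5-dimethyl enedione 9 by one dissolving-metal reduction that sets C10 (trans fusion) and C3 (equatorial OH).
3. 9 comes from spiro-epoxide 7 by a semipinacol ring expansion of ring A from five to six members: the quaternary carbon shifts 1,2 and the new ring carbon C4 arrives with its methyl and its configuration.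
4. 7 comes from the Hajos–Parrish ketone 5 (Wittig ethylidenation, face-selective epoxidation), and 5 from dione 1 and enone 2; the proline aldol sets the quaternary centre.
5. Ring order: the cyclopentane of 1, then ring B (aldol), then ring A (by expansion of that cyclopentane).

Assumption: C-locants in the text use eremophilane numbering of the final skeleton (ring A = C1–C5 and C10, ring B = C5–C10, C14 on C5, C15 on C4, isopropenyl on C7); α is the face opposite the C5 methyl; 5 is used after recrystallisation to >99% ee.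

**Step 1**
Reactants: 1 2-methylcyclopentane-1,3-dione; 2 methyl vinyl ketone
Product: 3 2-methyl-2-(3-oxobutyl)cyclopentane-1,3-dione
Conditions: H2O, AcOH (cat.), 75 °C
Reagents that add atoms: none
Why: Michael addition of the acidic cyclic 1,3-dione to the enone, which stops cleanly at the triketone in water.

**Step 2**
Reactants: 3 2-methyl-2-(3-oxobutyl)cyclopentane-1,3-dione
Product: 5 (7aS)-7a-methyl-2,3,7,7a-tetrahydro-1H-indene-1,5(6H)-dione, via Hajos ketol 4 (not isolated)
Conditions: (S)-proline (3 mol %), DMF, 20 °C; then H2SO4 (cat.), DMF, 95 °C; recrystallisation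
Reagents that add atoms: none
Why: Hajos–Parrish reaction, in which the proline enamine aldol differentiates the two enantiotopic ring carbonyls and sets the quaternary centre (future C5) as S, and acid then dehydrates the cis-ketol to the enone.

**Step 3**
Reactants: 5 (7aS)-7a-methyl-2,3,7,7a-tetrahydro-1H-indene-1,5(6H)-dione
Product: 6 (7aR,Z)-1-ethylidene-7a-methyl-1,2,3,6,7,7a-hexahydro-5H-inden-5-one
Conditions: EtPPh3Br, KOtBu, THF, 0 → 45 °C
Reagents that add atoms: ethyltriphenylphosphonium bromide, CC[P+](c1ccccc1)(c1ccccc1)c1ccccc1.[Br-]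
Why: Wittig olefination, where the non-stabilised ylide takes the saturated cyclopentanone and leaves the conjugated carbonyl (as in 17-ethylidenation of androst-4-ene-3,17-dione) and gives the Z alkene with the new methyl cis to the quaternary carbon.

**Step 4**
Reactants: 6 (7aR,Z)-1-ethylidene-7a-methyl-1,2,3,6,7,7a-hexahydro-5H-inden-5-one
Product: 7 (1R,3'S,7aS)-3',7a-dimethyl-2,3,7,7a-tetrahydrospiro[indene-1,2'-oxiran]-5(6H)-one
Conditions: mCPBA (1.05 equiv), CH2Cl2, 0 °C
Reagents that add atoms: mCPBA (3-chloroperoxybenzoic acid), OOC(=O)c1cccc(Cl)c1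
Why: Prilezhaev epoxidation, in which the electron-rich trisubstituted exocyclic alkene reacts far faster than the enone and the peracid comes from the α face opposite the angular methyl, so alkene geometry plus face selectivity fix the configuration of the future C4.

**Step 5**
Reactants: 7 (1R,3'S,7aS)-3',7a-dimethyl-2,3,7,7a-tetrahydrospiro[indene-1,2'-oxiran]-5(6H)-one
Product: 9 (1R,8aR)-1,8a-dimethyl-1,3,4,7,8,8a-hexahydronaphthalene-2,6-dione, via lithium iodohydrin alkoxide 8 (not isolated)
Conditions: LiI (30 mol %), DMPU (60 mol %), toluene, 80 °C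
Reagents that add atoms: none
Why: Proposed new method: a lithium-iodide-catalysed, stereoretentive ring-expanding epoxide isomerisation in which iodide opens the epoxide at the secondary carbon C4 with inversion, and the tertiary lithium alkoxide 8 then expels iodide while the antiperiplanar C3–C5 bond shifts to C4 with a second inversion (the quaternary C5 is the better migrating group and migrates with retention, from the conformer with C–I turned away from the angular methyl), so that the C3 ketone forms, ring A becomes six-membered and the C4 methyl ends cis to the C5 methyl while iodide turns over; the closest known reaction types are the lithium-halide-catalysed epoxide-to-carbonyl rearrangement through halohydrin salts, the magnesium halohydrin ring enlargement and the deaminative semipinacol D-ring enlargement of 17-hydroxy-20-amino steroids.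

**Step 6**
Reactants: 9 (1R,8aR)-1,8a-dimethyl-1,3,4,7,8,8a-hexahydronaphthalene-2,6-dione
Product: 11 (4aS,5R,6R,8aS)-6-hydroxy-4a,5-dimethyloctahydronaphthalen-2(1H)-one, via dilithium alkoxide enolate 10 (not isolated)
Conditions: Li (4.4 equiv), t-BuOH (2.1 equiv), NH3(l)/THF, −78 °C (9 added to the blue solution); then NH4Cl
Reagents that add atoms: none
Why: Birch-type dissolving-metal reduction, in which the enone is protonated axially at C10 anti to the C5 methyl to give the trans-fused enolate (inert until the quench) and the C3 ketone is reduced through its ketyl to the thermodynamically preferred equatorial 3α-alkoxide trans to the C4 methyl, too fast at −78 °C for C4 to epimerise.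

**Step 7**
Reactants: 11 (4aS,5R,6R,8aS)-6-hydroxy-4a,5-dimethyloctahydronaphthalen-2(1H)-one; 12 2-bromopropene
Product: 14 (3S,4aS,5R,6R,8aS)-6-hydroxy-4a,5-dimethyl-3-(prop-1-en-2-yl)octahydronaphthalen-2(1H)-one, via dilithium dienolate 13 (not isolated)
Conditions: 12 (1.3 equiv), Pd2(dba)3 (2.5 mol %), P(t-Bu)3 (10 mol %), LiN(SiMe3)2 (3.2 equiv), THF, 23 °C; then AcOH, −78 °C
Reagents that add atoms: none
Why: Palladium-catalysed α-alkenylation of a ketone enolate, where the trans-decalone enolises towards C7 (as 3-oxo-5α-steroids do towards C2), the product rests as dienolate 13 so it neither reacts twice nor conjugates, and axial kinetic protonation at C7 gives the β,γ-unsaturated ketone with the equatorial 7α-isopropenyl group.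

**Step 8**
Reactants: 14 (3S,4aS,5R,6R,8aS)-6-hydroxy-4a,5-dimethyl-3-(prop-1-en-2-yl)octahydronaphthalen-2(1H)-one; 15 3-methylbut-2-enoyl chloride
Product: 16 (1R,2R,4aS,7S,8aS)-1,8a-dimethyl-6-oxo-7-(prop-1-en-2-yl)decahydronaphthalen-2-yl 3-methylbut-2-enoate
Conditions: 15 (1.3 equiv), pyridine, DMAP (10 mol %), CH2Cl2, 0 °C
Reagents that add atoms: none
Why: DMAP-catalysed acylation of the equatorial secondary alcohol, with pyridine as a base weak enough to avoid vinylketene formation and deconjugation of the senecioyl unit or of the isopropenyl ketone.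

**Step 9**
Reactants: 16 (1R,2R,4aS,7S,8aS)-1,8a-dimethyl-6-oxo-7-(prop-1-en-2-yl)decahydronaphthalen-2-yl 3-methylbut-2-enoate
Product: 18 (1R,2R,4aR,5S,7S,8aR)-5-hydroxy-1,8a-dimethyl-6-oxo-7-(prop-1-en-2-yl)decahydronaphthalen-2-yl 3-methylbut-2-enoate, via potassium enolate 17 (not isolated)
Conditions: KN(SiMe3)2 (1.15 equiv), THF, −78 °C (16 added to base); then 3-phenyl-2-(phenylsulfonyl)oxaziridine (1.4 equiv), −78 °C; then NH4Cl
Reagents that add atoms: 3-phenyl-2-(phenylsulfonyl)oxaziridine, O=S(=O)(c1ccccc1)N1OC1c1ccccc1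
Why: Davis oxidation of a kinetic enolate, where the bulky amide base takes a proton from the C9 methylene and not the tertiary C7–H, and the oxaziridine delivers oxygen to the α face of C9, anti to the 1,3-related axial C5 methyl, giving the equatorial 9α-hydroxy ketone.

**Step 10**
Reactants: 18 (1R,2R,4aR,5S,7S,8aR)-5-hydroxy-1,8a-dimethyl-6-oxo-7-(prop-1-en-2-yl)decahydronaphthalen-2-yl 3-methylbut-2-enoate; 19 (E)-2-methylbut-2-enoyl chloride
Product: 20 (1R,2R,4aR,5S,7S,8aR)-1,8a-dimethyl-5-{[(2E)-2-methylbut-2-enoyl]oxy}-6-oxo-7-(prop-1-en-2-yl)decahydronaphthalen-2-yl 3-methylbut-2-enoate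
Conditions: 19 (1.5 equiv), pyridine, DMAP (20 mol %), CH2Cl2, 0 → 23 °C
Reagents that add atoms: none
Why: DMAP-catalysed esterification of the α-ketol hydroxyl with the configurationally stable E acid chloride; C7 and C9 both carry their substituents equatorially, so the mild base does not erode them.

**Compound list**
1 | 2-methylcyclopentane-1,3-dione | CC1C(=O)CCC1=O | starting material
2 | methyl vinyl ketone (but-3-en-2-one) | CC(=O)C=C | starting material
3 | 2-methyl-2-(3-oxobutyl)cyclopentane-1,3-dione | CC(=O)CCC1(C)C(=O)CCC1=O | intermediate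
4 | (3aS,7aS)-3a-hydroxy-7a-methylhexahydro-1H-indene-1,5(4H)-dione (cis-fused Hajos ketol) | C[C@]12CCC(=O)C[C@@]1(O)CCC2=O | intermediate
5 | (7aS)-7a-methyl-2,3,7,7a-tetrahydro-1H-indene-1,5(6H)-dione (Hajos–Parrish ketone) | C[C@]12CCC(=O)C=C1CCC2=O | intermediate
6 | (7aR,Z)-1-ethylidene-7a-methyl-1,2,3,6,7,7a-hexahydro-5H-inden-5-one | C/C=C1\[C@@]2(C)CCC(=O)C=C2CC1 | intermediate
7 | (1R,3'S,7aS)-3',7a-dimethyl-2,3,7,7a-tetrahydrospiro[indene-1,2'-oxiran]-5(6H)-one (epoxide oxygen on the face opposite the angular methyl) | C[C@@H]1O[C@]12[C@@]3(C)CCC(=O)C=C3CC2 | intermediate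
8 | lithium (1R,7aS)-1-[(1R)-1-iodoethyl]-7a-methyl-5-oxo-2,3,5,6,7,7a-hexahydro-1H-inden-1-olate | C[C@@H](I)[C@]1([O-])[C@@]2(C)CCC(=O)C=C2CC1.[Li+] | intermediate
9 | (1R,8aR)-1,8a-dimethyl-1,3,4,7,8,8a-hexahydronaphthalene-2,6-dione (cis-4,5-dimethyl, 3,8-dioxo, C9=C10) | C1C[C@]2(C)[C@@H](C)C(=O)CCC2=CC1=O | intermediate
10 | dilithium (4aS,5R,6R,8aS)-4a,5-dimethyl-3,4,4a,5,6,7,8,8a-octahydronaphthalene-2,6-bis(olate) (3α-alkoxide and C8=C9 enolate, trans-fused) | C1C[C@]2(C)[C@@H](C)[C@H](O[Li])CC[C@H]2C=C1O[Li] | intermediate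
11 | (4aS,5R,6R,8aS)-6-hydroxy-4a,5-dimethyloctahydronaphthalen-2(1H)-one (trans-fused, 3α-OH, 4β- and 5β-methyl) | C1C[C@]2(C)[C@@H](C)[C@H](O)CC[C@H]2CC1=O | intermediate
12 | 2-bromopropene | CC(Br)=C | starting material
13 | dilithium (4aS,5R,6R,8aS)-4a,5-dimethyl-3-(prop-1-en-2-yl)-1,4,4a,5,6,7,8,8a-octahydronaphthalene-2,6-bis(olate) (3α-alkoxide and C7=C8 dienolate) | [Li]OC1=C(C(C)=C)C[C@]2(C)[C@@H](C)[C@H](O[Li])CC[C@H]2C1 | intermediate
14 | (3S,4aS,5R,6R,8aS)-6-hydroxy-4a,5-dimethyl-3-(prop-1-en-2-yl)octahydronaphthalen-2(1H)-one | C=C(C)[C@@H]1C[C@]2(C)[C@@H](C)[C@H](O)CC[C@H]2CC1=O | intermediate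
15 | 3-methylbut-2-enoyl chloride (senecioyl chloride) | CC(C)=CC(=O)Cl | starting material
16 | (1R,2R,4aS,7S,8aS)-1,8a-dimethyl-6-oxo-7-(prop-1-en-2-yl)decahydronaphthalen-2-yl 3-methylbut-2-enoate | C=C(C)[C@@H]1C[C@]2(C)[C@@H](C)[C@H](OC(=O)C=C(C)C)CC[C@H]2CC1=O | intermediate
17 | potassium (3S,4aS,5R,6R,8aS)-4a,5-dimethyl-6-[(3-methylbut-2-enoyl)oxy]-3-(prop-1-en-2-yl)-3,4,4a,5,6,7,8,8a-octahydronaphthalen-2-olate (C8=C9 enolate of 16) | C=C(C)[C@@H]1C[C@]2(C)[C@@H](C)[C@H](OC(=O)C=C(C)C)CC[C@H]2C=C1O[K] | intermediate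
18 | (1R,2R,4aR,5S,7S,8aR)-5-hydroxy-1,8a-dimethyl-6-oxo-7-(prop-1-en-2-yl)decahydronaphthalen-2-yl 3-methylbut-2-enoate | C=C(C)[C@@H]1C[C@]2(C)[C@@H](C)[C@H](OC(=O)C=C(C)C)CC[C@H]2[C@H](O)C1=O | intermediate
19 | (E)-2-methylbut-2-enoyl chloride (tigloyl chloride) | C/C=C(\C)C(=O)Cl | starting material
20 | (1R,2R,4aR,5S,7S,8aR)-1,8a-dimethyl-5-{[(2E)-2-methylbut-2-enoyl]oxy}-6-oxo-7-(prop-1-en-2-yl)decahydronaphthalen-2-yl 3-methylbut-2-enoate (CNP0164025.1) | C=C(C)[C@@H]1C[C@]2(C)[C@@H](C)[C@H](OC(=O)C=C(C)C)CC[C@H]2[C@H](OC(=O)/C(C)=C/C)C1=O | target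

**Total step count:** 10. **Longest linear sequence:** 10 steps (fully linear from 1 and 2).

**Steps most likely to fail**

Step 5 (the proposed new step). The risks are opening of the epoxide at the tertiary carbon (leading to a 1-acetyl product by hydride shift), migration of the ring methylene in place of the quaternary carbon, and vinylogous retro-aldol cleavage of the tertiary alkoxide. The fallback uses known chemistry, sets out from 7 and returns at 9. NaN3/NH4Cl in DMF–H2O at 80 °C opens the epoxide at C4 with inversion to the azido alcohol (1R,7aS)-1-[(1R)-1-azidoethyl]-1-hydroxy-7a-methyl-1,2,3,6,7,7a-hexahydro-5H-inden-5-one F1. PPh3 in THF–H2O reduces it to the amino alcohol (1R,7aS)-1-[(1R)-1-aminoethyl]-1-hydroxy-7a-methyl-1,2,3,6,7,7a-hexahydro-5H-inden-5-one F2. NaNO2 in aqueous AcOH at 0 °C then effects the classical Tiffeneau–Demjanov (deaminative semipinacol) ring enlargement to 9, with the same double inversion at C4 and the steroid-precedented migration of the quaternary carbon.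

Step 7. The risks are competing alkenylation at C9, oxidation of the free C3 alkoxide by the alkenylpalladium intermediate, and drift of the isopropenyl double bond into conjugation. The fallback sets out from 11 and returns at 16. The dianion of 11 (LDA, 2.2 equiv, THF, −78 °C) is added to acetone to give the aldol (3S,4aS,5R,6R,8aS)-6-hydroxy-3-(2-hydroxypropan-2-yl)-4a,5-dimethyloctahydronaphthalen-2(1H)-one F3. 15 with pyridine/DMAP acylates only the secondary hydroxyl to give (1R,2R,4aS,7S,8aS)-7-(2-hydroxypropan-2-yl)-1,8a-dimethyl-6-oxodecahydronaphthalen-2-yl 3-methylbut-2-enoate F4. Burgess reagent (benzene, 50 °C) dehydrates the tertiary carbinol towards the methyl groups to give 16.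

Step 9. The risks are deprotonation at the doubly activated C7–H in place of C9, and addition of the enolate to the sulfonimine by-product. The fallback sets out from 16 and returns at 18. D-proline (30 mol %) and nitrosobenzene in DMSO at 20 °C carry out an enamine α-aminoxylation, the enamine forming away from the substituted C7, to give (1R,2R,4aR,5S,7S,8aR)-1,8a-dimethyl-6-oxo-5-[(phenylamino)oxy]-7-(prop-1-en-2-yl)decahydronaphthalen-2-yl 3-methylbut-2-enoate F5. CuSO4 (30 mol %) in MeOH at 0 °C cleaves the N–O bond to give 18.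

**Further compounds**
F1 | step 5 | (1R,7aS)-1-[(1R)-1-azidoethyl]-1-hydroxy-7a-methyl-1,2,3,6,7,7a-hexahydro-5H-inden-5-one | C[C@@H](N=[N+]=[N-])[C@]1(O)[C@@]2(C)CCC(=O)C=C2CC1
F2 | step 5 | (1R,7aS)-1-[(1R)-1-aminoethyl]-1-hydroxy-7a-methyl-1,2,3,6,7,7a-hexahydro-5H-inden-5-one | C[C@@H](N)[C@]1(O)[C@@]2(C)CCC(=O)C=C2CC1
F3 | step 7 | (3S,4aS,5R,6R,8aS)-6-hydroxy-3-(2-hydroxypropan-2-yl)-4a,5-dimethyloctahydronaphthalen-2(1H)-one | CC(C)(O)[C@@H]1C[C@]2(C)[C@@H](C)[C@H](O)CC[C@H]2CC1=O
F4 | step 7 | (1R,2R,4aS,7S,8aS)-7-(2-hydroxypropan-2-yl)-1,8a-dimethyl-6-oxodecahydronaphthalen-2-yl 3-methylbut-2-enoate | CC(C)(O)[C@@H]1C[C@]2(C)[C@@H](C)[C@H](OC(=O)C=C(C)C)CC[C@H]2CC1=O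
F5 | step 9 | (1R,2R,4aR,5S,7S,8aR)-1,8a-dimethyl-6-oxo-5-[(phenylamino)oxy]-7-(prop-1-en-2-yl)decahydronaphthalen-2-yl 3-methylbut-2-enoate | C=C(C)[C@@H]1C[C@]2(C)[C@@H](C)[C@H](OC(=O)C=C(C)C)CC[C@H]2[C@H](ONc3ccccc3)C1=O
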